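**Strategy.** The cyclohexane ring (cladiellin numbering: C1, C10–C14; C1 is the ring-fusion CH next to C2–O, C11 the acylated carbinol, C14 carries the lactone branch) is cut at C1–C14 and C12–C13. The 1,4-relation of oxygenated C11 and branched C14 is the pattern of a 2-alkoxydiene plus enone Diels–Alder adduct. In one flask a bridged enol triflate, 1-ethoxyvinylstannane and methyl vinyl ketone are joined by Stille coupling, [4+2] cycloaddition on the face away from the oxonene bridge, and base equilibration at C14. The precursor is an 11-oxabicyclo[6.2.1]undecenone obtained by oxonium-ylide ring expansion of a tetrahydropyran built from (S)-linalool.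

Key step: step 11

Remark: (S)-(+)-linalool and the L-fructose-derived Shi ketone are taken as purchasable. Locants follow cladiellin numbering: C1 ring-fusion CH bonded to C2, C10 and C14; C2 and C9 the ether CH–O carbons; C3 C(Me)–O; C6=C7(Me) the ring alkene; C10 the other ring-fusion CH; C11 C(Me)–O; C12 and C13 CH2; C14 CH; C15 CH(C17H3); C16 the lactone C=O.

Step 1
Reactants: 1 (S)-(+)-linalool; 2 acryloyl chloride
Product: 3 (3S)-3,7-dimethylocta-1,6-dien-3-yl prop-2-enoate
Conditions: n-BuLi, THF, −78 °C; then 2, −78 → 0 °C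
Reagents that add atoms: none
Why: O-acylation of the lithium alkoxide of the hindered tertiary alcohol by the acid chloride (alkoxide acylation) should proceed without touching the C3 stereocentre, which comes from the chiral pool.

Step 2
Reactants: 3 linalyl acrylate
Product: 4 (3S)-5-[(2S)-3,3-dimethyloxiran-2-yl]-3-methylpent-1-en-3-yl prop-2-enoate
Conditions: L-fructose-derived Shi ketone (30 mol%), KHSO5 (as 2KHSO5·KHSO4·K2SO4), K2CO3, Bu4NHSO4, Na2B4O7 buffer, MeCN–CH2(OMe)2–H2O, 0 °C
Reagents that add atoms: potassium peroxymonosulfate, [K+].[O-]S(=O)(=O)OO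
Why: Shi asymmetric epoxidation: the chiral dioxirane attacks only the electron-rich trisubstituted alkene (vinyl and acrylate are too electron-poor) through a spiro transition state, and the L-fructose-derived catalyst should give the 6S epoxide, the D-fructose-derived one being known to give R at such CH carbons.

Step 3
Reactants: 4 epoxy acrylate
Product: 5 (5S)-5-{2-[(2S)-3,3-dimethyloxiran-2-yl]ethyl}-5-methylfuran-2(5H)-one
Conditions: second-generation Grubbs catalyst RuCl2(=CHPh)(PCy3)(H2IMes) (5 mol%), toluene, 80 °C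
Reagents that add atoms: none
Why: Ring-closing metathesis between the vinyl group and the acrylate forms the butenolide and releases ethene; the epoxide is inert and, with the trisubstituted alkene already masked, no competing cyclopentene closure is possible.

Step 4
Reactants: 5 epoxy butenolide
Product: 8 cis-fused bicyclic lactone (3aS,5S,7aS)-7a-methyl-5-(prop-1-en-2-yl)hexahydro-2H-furo[3,2-b]pyran-2-one, via allyl silyl ether 6 (not isolated), via hydroxy butenolide 7 (not isolated)
Conditions: Me3SiOTf, DBU, toluene, 0 → 23 °C; then Bu4NF, THF, 0 → 23 °C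
Reagents that add atoms: trimethylsilyl trifluoromethanesulfonate, C[Si](C)(C)OS(=O)(=O)C(F)(F)F (atoms kept only in intermediate 6)
Why: Silyl-triflate-mediated epoxide-to-allyl silyl ether isomerisation (the C7–O bond ionises at the tertiary carbon, the amidine removes a methyl proton, C6 is untouched) is followed by fluoride desilylation and intramolecular 6-exo oxa-Michael addition of the C6 alkoxide to the butenolide; C2 is set because a γ-lactone can only be cis-fused to the new tetrahydropyran, so the C3 centre dictates the face.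

Step 5
Reactants: 8 bicyclic lactone
Product: 9 2-[(2S,3S,6S)-3-hydroxy-3-methyl-6-(prop-1-en-2-yl)oxan-2-yl]-N-methoxy-N-methylacetamide
Conditions: MeNH(OMe)·HCl, i-PrMgCl, THF, −20 → 0 °C
Reagents that add atoms: N,O-dimethylhydroxylamine hydrochloride, CNOC.Cl
Why: Weinreb aminolysis of the γ-lactone by the chloromagnesium amide opens the ring and frees the tertiary C3 alcohol; no stereocentre is affected.

Step 6
Reactants: 9 hydroxy Weinreb amide
Product: 10 N-methoxy-N-methyl-2-[(2S,3S,6S)-3-methyl-6-(prop-1-en-2-yl)-3-(triethylsilyloxy)oxan-2-yl]acetamide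
Conditions: Et3SiOTf, 2,6-lutidine, CH2Cl2, −78 → 0 °C
Reagents that add atoms: triethylsilyl trifluoromethanesulfonate, CC[Si](CC)(CC)OS(=O)(=O)C(F)(F)F
Why: Silyl ether protection of the hindered tertiary alcohol with a silyl triflate and a hindered pyridine base, done promptly so that the γ-hydroxy amide cannot relactonise.

Step 7
Reactants: 10 silylated Weinreb amide
Product: 11 1-[(2S,3S,6S)-3-methyl-6-(prop-1-en-2-yl)-3-(triethylsilyloxy)oxan-2-yl]propan-2-one
Conditions: MeMgBr, THF, 0 °C
Reagents that add atoms: methylmagnesium bromide, C[Mg]Br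
Why: Weinreb ketone synthesis: the chelated tetrahedral intermediate stops the Grignard addition at the methyl ketone.

Step 8
Reactants: 11 methyl ketone
Product: 13 1-diazo-3-[(2S,3S,6S)-3-methyl-6-(prop-1-en-2-yl)-3-(triethylsilyloxy)oxan-2-yl]propan-2-one, via trifluoroacetyl diketone 12 (not isolated)
Conditions: LiN(SiMe3)2, THF, −78 °C; CF3CO2CH2CF3; then MsN3, Et3N, H2O, MeCN, 23 °C
Reagents that add atoms: methanesulfonyl azide, CS(=O)(=O)N=[N+]=[N-]; 2,2,2-trifluoroethyl trifluoroacetate, O=C(OCC(F)(F)F)C(F)(F)F (atoms kept only in intermediate 12)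
Why: Detrifluoroacetylative diazo transfer (Danheiser): the kinetic lithium enolate on the methyl side is trifluoroacetylated, and the activated diketone undergoes diazo transfer with loss of the trifluoroacetyl group to give the terminal diazoketone.

Step 9
Reactants: 13 diazoketone
Product: 15 (1S,2S,5Z,8S)-2,6-dimethyl-2-(triethylsilyloxy)-11-oxabicyclo[6.2.1]undec-5-en-9-one, via oxonium ylide 14 (not isolated)
Conditions: Cu(CF3COCHCOCF3)2 (5 mol%), CH2Cl2, 40 °C
Reagents that add atoms: none
Why: Copper carbenoid formation, attack of the ring oxygen to give a bicyclic oxonium ylide and [2,3]-sigmatropic rearrangement through the isopropenyl group (three-carbon ring expansion of the tetrahydropyran) should give the bridged oxonene; C9 is fixed by the ylide geometry (only the cis ether bridge can form) and the envelope transition state favours the Z ring alkene.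

Step 10
Reactants: 15 bicyclic ketone
Product: 16 (1S,2S,5Z,8S)-2,6-dimethyl-2-(triethylsilyloxy)-11-oxabicyclo[6.2.1]undeca-5,9-dien-9-yl trifluoromethanesulfonate
Conditions: NaN(SiMe3)2, THF, −78 °C; then PhNTf2
Reagents that add atoms: N-phenylbis(trifluoromethanesulfonimide), O=S(=O)(N(c1ccccc1)S(=O)(=O)C(F)(F)F)C(F)(F)F
Why: Kinetic enolisation occurs towards the C1 methylene (the other α-carbon is the bridgehead C9), and O-sulfonylation of the sodium enolate gives the enol triflate.

Step 11
Reactants: 16 enol triflate; 17 tributyl(1-ethoxyvinyl)stannane; 18 methyl vinyl ketone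
Product: 21 tricyclic enol ether ketone (14-acetyl-11-ethoxy-3-triethylsilyloxy tricycle; C10=C11; 1S,2S,3S,6Z,9S,14R; acetyl trans to C2), via ethoxy diene 19 (not isolated), via C14-epimeric adduct 20 (not isolated)
Conditions: 17, Pd(PPh3)4 (5 mol%), LiCl, THF, 65 °C; then 18, BHT (cat.), toluene, 110 °C (sealed tube); then K2CO3, MeOH, 23 °C
Reagents that add atoms: none
Why: Oxidative addition of zerovalent palladium to the enol triflate, transmetalation from tin and reductive elimination (Stille coupling) give the 2-ethoxy-1,3-diene C1=C10–C11(OEt)=C12, which without isolation undergoes a thermal normal-electron-demand Diels–Alder reaction with methyl vinyl ketone; the closest known reaction type is the intermolecular [4+2] cycloaddition of bridged 2-alkoxydienes used for cladiellin cores. The cyclohexene ring (C1, C10, C11, C12, C13, C14) is closed by intermolecular [4+2] annulation that forms C1–C14 and C12–C13 in one event. Regiochemistry follows the para rule: the nucleophilic diene terminus C12 bonds to the enone β-carbon C13, so the acetyl-bearing carbon C14 bonds to C1. C1 is set by approach of the dienophile to the diene face opposite the six-carbon bridge C3–C8, the face that carries only H2 and H9. C14 is set under thermodynamic control: K2CO3 in methanol epimerises the α-keto centre of the endo adduct so that the acetyl group ends up trans to C2 and pseudo-equatorial. The enol ether C10=C11 left by the cycloaddition keeps C11 at the ketone oxidation level and lets C10 be set later by protonation.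

Step 12
Reactants: 21 tricyclic methyl ketone
Product: 22 alkenyl triflate (C15(OTf)=C17H2 on C14; enol ether and silyl ether intact)
Conditions: KN(SiMe3)2, THF, −78 °C; then PhNTf2
Reagents that add atoms: N-phenylbis(trifluoromethanesulfonimide), O=S(=O)(N(c1ccccc1)S(=O)(=O)C(F)(F)F)C(F)(F)F
Why: Kinetic deprotonation of the methyl ketone at the unhindered methyl group and O-triflation of the potassium enolate (enol triflate formation) leave the tetrasubstituted enol ether and the C14 centre untouched.

Step 13
Reactants: 22 alkenyl triflate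
Product: 23 2-substituted acrylic acid (C15=C17H2, C16 carboxylic acid; enol ether and silyl ether intact)
Conditions: Pd(OAc)2 (5 mol%), PPh3, CO (1 atm), Et3N, DMF–H2O, 60 °C
Reagents that add atoms: carbon monoxide, [C-]#[O+]; water, O
Why: Palladium-catalysed hydroxycarbonylation of the alkenyl triflate (oxidative addition, CO insertion, capture of the acylpalladium by water) installs C16 as the acid under basic conditions that spare the enol ether and the silyl ether.

Step 14
Reactants: 23 acrylic acid enol ether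
Product: 24 keto hydroxy acrylic acid (11-oxo, 3-hydroxy, cis ring fusion; 1S,2S,3S,6Z,9S,10R,14R)
Conditions: 2 M aq. HCl, THF–MeOH, 23 °C
Reagents that add atoms: water, O
Why: Acid hydrolysis of the enol ether and of the tertiary silyl ether; C10 is set on protonation under thermodynamic control, the cis-fused hydroisobenzofuranone being the only unstrained ring fusion on the bridged tetrahydrofuran.

Step 15
Reactants: 24 keto hydroxy acrylic acid
Product: 25 (15R)-keto hydroxy acid (C15 H and CH3, C16 acid)
Conditions: Ru(OAc)2[(R)-BINAP] (2 mol%), H2 (100 atm), MeOH, 23 °C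
Reagents that add atoms: none
Why: Carboxylate-directed asymmetric hydrogenation of the 2-substituted acrylic acid (Noyori hydrogenation): by analogy with 2-arylacrylic acids the R ligand should give the 15R acid, and neither the ketone nor the trisubstituted ring alkene is reduced.

Step 16
Reactants: 25 keto hydroxy acid
Product: 27 keto lactone (C3–O–C16 seven-membered lactone; 11-oxo), via mixed anhydride 26 (not isolated)
Conditions: 2,4,6-trichlorobenzoyl chloride, Et3N, THF, 23 °C; then DMAP, toluene, 80 °C, high dilution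
Reagents that add atoms: 2,4,6-trichlorobenzoyl chloride, O=C(Cl)c1c(Cl)cc(Cl)cc1Cl (atoms kept only in intermediate 26)
Why: Yamaguchi lactonisation: DMAP attacks the mixed anhydride and the acylpyridinium acylates the only hydroxyl group, the tertiary C3–OH, closing the seven-membered lactone without touching C15.

Step 17
Reactants: 27 keto lactone; 28 butanoic anhydride
Product: 30 target CNP0294597.2, via chloromagnesium alkoxide 29 (not isolated)
Conditions: MeMgCl, THF, −78 → −20 °C; then 28, DMAP (cat.), −20 → 23 °C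
Reagents that add atoms: methylmagnesium chloride, C[Mg]Cl
Why: Grignard 1,2-addition to the C11 ketone, much faster than attack on the hindered tertiary-alkyl lactone, should occur from the convex face of the cis-fused bicycle (the face of H10 and H1, opposite the C9–O arm), placing methyl cis to H10 and oxygen on the tetrahydrofuran side (11R); O-acylation of the magnesium alkoxide in the same flask avoids a separate esterification of the hindered tertiary alcohol.

**Compound list**
1 | (S)-(+)-linalool, (3S)-3,7-dimethylocta-1,6-dien-3-ol | C=C[C@@](C)(O)CCC=C(C)C | starting material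
2 | acryloyl chloride | C=CC(=O)Cl | starting material
3 | (3S)-3,7-dimethylocta-1,6-dien-3-yl prop-2-enoate | C=C[C@@](C)(OC(=O)C=C)CCC=C(C)C | intermediate
4 | (3S)-5-[(2S)-3,3-dimethyloxiran-2-yl]-3-methylpent-1-en-3-yl prop-2-enoate | C=C[C@@](C)(OC(=O)C=C)CC[C@@H]1OC1(C)C | intermediate
5 | (5S)-5-{2-[(2S)-3,3-dimethyloxiran-2-yl]ethyl}-5-methylfuran-2(5H)-one | O=C1C=C[C@](C)(CC[C@@H]2OC2(C)C)O1 | intermediate
6 | (5S)-5-methyl-5-[(3S)-4-methyl-3-(trimethylsilyloxy)pent-4-en-1-yl]furan-2(5H)-one | O=C1C=C[C@](C)(CC[C@H](O[Si](C)(C)C)C(C)=C)O1 | intermediate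
7 | (5S)-5-[(3S)-3-hydroxy-4-methylpent-4-en-1-yl]-5-methylfuran-2(5H)-one | O=C1C=C[C@](C)(CC[C@H](O)C(C)=C)O1 | intermediate
8 | (3aS,5S,7aS)-7a-methyl-5-(prop-1-en-2-yl)hexahydro-2H-furo[3,2-b]pyran-2-one | O=C1C[C@@H]2O[C@H](C(C)=C)CC[C@]2(C)O1 | intermediate
9 | 2-[(2S,3S,6S)-3-hydroxy-3-methyl-6-(prop-1-en-2-yl)oxan-2-yl]-N-methoxy-N-methylacetamide | CON(C)C(=O)C[C@@H]1O[C@H](C(C)=C)CC[C@]1(C)O | intermediate
10 | N-methoxy-N-methyl-2-[(2S,3S,6S)-3-methyl-6-(prop-1-en-2-yl)-3-(triethylsilyloxy)oxan-2-yl]acetamide | CON(C)C(=O)C[C@@H]1O[C@H](C(C)=C)CC[C@]1(C)O[Si](CC)(CC)CC | intermediate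
11 | 1-[(2S,3S,6S)-3-methyl-6-(prop-1-en-2-yl)-3-(triethylsilyloxy)oxan-2-yl]propan-2-one | CC(=O)C[C@@H]1O[C@H](C(C)=C)CC[C@]1(C)O[Si](CC)(CC)CC | intermediate
12 | 1,1,1-trifluoro-5-[(2S,3S,6S)-3-methyl-6-(prop-1-en-2-yl)-3-(triethylsilyloxy)oxan-2-yl]pentane-2,4-dione | O=C(CC(=O)C[C@@H]1O[C@H](C(C)=C)CC[C@]1(C)O[Si](CC)(CC)CC)C(F)(F)F | intermediate
13 | 1-diazo-3-[(2S,3S,6S)-3-methyl-6-(prop-1-en-2-yl)-3-(triethylsilyloxy)oxan-2-yl]propan-2-one | [N-]=[N+]=CC(=O)C[C@@H]1O[C@H](C(C)=C)CC[C@]1(C)O[Si](CC)(CC)CC | intermediate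
14 | bicyclic oxonium ylide (O+ shared by the oxane and a 3-oxotetrahydrofuran ring, carbanion C9 between O+ and C=O) | O=C1C[C@@H]2[O+]([CH-]1)[C@H](C(C)=C)CC[C@]2(C)O[Si](CC)(CC)CC | intermediate
15 | (1S,2S,5Z,8S)-2,6-dimethyl-2-(triethylsilyloxy)-11-oxabicyclo[6.2.1]undec-5-en-9-one | O=C1C[C@@H]2O[C@H]1C/C(C)=C\CC[C@]2(C)O[Si](CC)(CC)CC | intermediate
16 | (1S,2S,5Z,8S)-2,6-dimethyl-2-(triethylsilyloxy)-11-oxabicyclo[6.2.1]undeca-5,9-dien-9-yl trifluoromethanesulfonate | O=S(=O)(OC1=C[C@@H]2O[C@H]1C/C(C)=C\CC[C@]2(C)O[Si](CC)(CC)CC)C(F)(F)F | intermediate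
17 | tributyl(1-ethoxyvinyl)stannane | CCCC[Sn](CCCC)(CCCC)C(=C)OCC | starting material
18 | methyl vinyl ketone (but-3-en-2-one) | CC(=O)C=C | starting material
19 | (1S,2S,5Z,8S)-9-(1-ethoxyvinyl)-2,6-dimethyl-2-(triethylsilyloxy)-11-oxabicyclo[6.2.1]undeca-5,9-diene | C=C(OCC)C1=C[C@@H]2O[C@H]1C/C(C)=C\CC[C@]2(C)O[Si](CC)(CC)CC | intermediate
20 | C14 epimer of 21 (endo adduct, acetyl cis to C2; 1S,2S,3S,6Z,9S,14S) | CCOC1=C2[C@@H]3C/C(C)=C\CC[C@](C)(O[Si](CC)(CC)CC)[C@@H](O3)[C@H]2[C@@H](C(C)=O)CC1 | intermediate
21 | 14-acetyl-11-ethoxy-3-(triethylsilyloxy) tricycle with C10=C11 enol ether (1S,2S,3S,6Z,9S,14R; acetyl trans to C2) | CCOC1=C2[C@@H]3C/C(C)=C\CC[C@](C)(O[Si](CC)(CC)CC)[C@@H](O3)[C@H]2[C@H](C(C)=O)CC1 | intermediate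
22 | alkenyl triflate of 21 (C15(OTf)=C17H2) | CCOC1=C2[C@@H]3C/C(C)=C\CC[C@](C)(O[Si](CC)(CC)CC)[C@@H](O3)[C@H]2[C@H](C(=C)OS(=O)(=O)C(F)(F)F)CC1 | intermediate
23 | acrylic acid (C15=C17H2, C16 acid) with 11-ethoxy enol ether and 3-silyl ether | CCOC1=C2[C@@H]3C/C(C)=C\CC[C@](C)(O[Si](CC)(CC)CC)[C@@H](O3)[C@H]2[C@H](C(=C)C(O)=O)CC1 | intermediate
24 | 3-hydroxy-11-oxo acrylic acid, cis-fused (1S,2S,3S,6Z,9S,10R,14R) | O=C1CC[C@@H](C(=C)C(O)=O)[C@H]2[C@@H]1[C@@H]1C/C(C)=C\CC[C@](C)(O)[C@H]2O1 | intermediate
25 | (15R)-3-hydroxy-11-oxo acid (1S,2S,3S,6Z,9S,10R,14R,15R) | O=C1CC[C@@H]([C@@H](C)C(O)=O)[C@H]2[C@@H]1[C@@H]1C/C(C)=C\CC[C@](C)(O)[C@H]2O1 | intermediate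
26 | mixed anhydride of 25 with 2,4,6-trichlorobenzoic acid | O=C1CC[C@@H]([C@@H](C)C(=O)OC(=O)c3c(Cl)cc(Cl)cc3Cl)[C@H]2[C@@H]1[C@@H]1C/C(C)=C\CC[C@](C)(O)[C@H]2O1 | intermediate
27 | 11-oxo 3,16-lactone (tetracyclic keto lactone; 1S,2S,3S,6Z,9S,10R,14R,15R) | O=C1CC[C@@H]2[C@H]3[C@@H]1[C@@H]1C/C(C)=C\CC[C@](C)(OC(=O)[C@@H]2C)[C@H]3O1 | intermediate
28 | butanoic anhydride | CCCC(=O)OC(=O)CCC | starting material
29 | chloromagnesium 11-alkoxide of the 11-methyl carbinol lactone | Cl[Mg]O[C@]1(C)CC[C@@H]2[C@H]3[C@@H]1[C@@H]1C/C(C)=C\CC[C@](C)(OC(=O)[C@@H]2C)[C@H]3O1 | intermediate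
30 | CNP0294597.2, 11-butanoyloxy 3,16-lactone (1S,2S,3S,6Z,9S,10R,11R,14R,15R) | CCCC(=O)O[C@]1(C)CC[C@@H]2[C@H]3[C@@H]1[C@@H]1C/C(C)=C\CC[C@](C)(OC(=O)[C@@H]2C)[C@H]3O1 | target

**Step count and risks**

Total step count: 17. Longest linear sequence: 17 steps (from 1).

Steps most likely to fail:

Step 16. The hindered tertiary C3 hydroxyl may be acylated too slowly in this medium-ring closure, so that intermolecular esterification or base-induced loss of the C15 configuration competes. The fallback sets out from 25 and replaces acyl substitution by addition to a ketene: TsCl and Et3N in toluene convert the acid into the carboxylic sulfonic mixed anhydride F1, which eliminates on warming to the alkylketene F2. The tertiary alcohol should add intramolecularly to the unhindered ketene carbon, and the resulting lactone enol should be protonated at C15 on the face of H14, returning to the route at 27.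

Step 15. Facial discrimination may be insufficient if the chiral catalyst and the substrate stereocentres are mismatched, or the hindered 2-(sec-alkyl)acrylic acid may be reduced sluggishly. The fallback sets out from 24 and sets C15 by substrate control in the rigid ring instead: Yamaguchi activation gives the mixed anhydride F3, which closes to the α-methylene lactone F4. Hydrogenation with RhCl(PPh3)3 and H2 in benzene should add hydrogen to the exocyclic alkene from the face of H14, away from the C13 methylene, and spare the trisubstituted ring alkene; the route is rejoined at 27.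

Step 9. Geometric control in the [2,3]-shift may be poor (E instead of Z ring alkene), and a competing 1,2-shift of the ylide is possible. The fallback sets out from 13: if the rearrangement delivers the E-configured bicyclic ketone F5, reversible thiyl radical addition (EtSH, AIBN, benzene, 80 °C) should equilibrate it to the less strained Z isomer, returning to the route at 15.

Further compounds
F1 | step 16 | mixed anhydride of 25 with 4-methylbenzenesulfonic acid | O=C1CC[C@@H]([C@@H](C)C(=O)OS(=O)(=O)c3ccc(C)cc3)[C@H]2[C@@H]1[C@@H]1C/C(C)=C\CC[C@](C)(O)[C@H]2O1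
F2 | step 16 | alkylketene from 25 (C15(CH3)=C16=O) | O=C1CC[C@@H](C(C)=C=O)[C@H]2[C@@H]1[C@@H]1C/C(C)=C\CC[C@](C)(O)[C@H]2O1
F3 | step 15 | mixed anhydride of 24 with 2,4,6-trichlorobenzoic acid | O=C1CC[C@@H](C(=C)C(=O)OC(=O)c3c(Cl)cc(Cl)cc3Cl)[C@H]2[C@@H]1[C@@H]1C/C(C)=C\CC[C@](C)(O)[C@H]2O1
F4 | step 15 | 11-oxo α-methylene 3,16-lactone | O=C1CC[C@@H]2[C@H]3[C@@H]1[C@@H]1C/C(C)=C\CC[C@](C)(OC(=O)C2=C)[C@H]3O1
F5 | step 9 | (5E)-isomer of 15 | O=C1C[C@@H]2O[C@H]1C/C(C)=C/CC[C@]2(C)O[Si](CC)(CC)CC
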